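## Structural features

The target is a ten-membered lactone (ring A: O1, C1 carbonyl, C2–C9) fused across C5–C6 to an oxirane (ring B). C9 carries an n-pentyl chain and O8 carries a (2E,4R)-2,4-dimethylhex-2-enoyl group. Seven contiguous stereocentres run from C3 to C9 and an eighth sits at C4′ of the acyl chain. The C3/C4 diol is threo, the C4–O/C5–O pair is threo, the epoxide is trans, and the C6–O/C7–OH, C7–OH/C8–O and C8–O/C9–O pairs are all erythro. The fragile features are the epoxide flanked by two carbinols (Payne rearrangement, neighbouring-group opening), the β-hydroxy lactone whose C4 hydroxyl is γ to the carbonyl (β-elimination, contraction to a γ-lactone) and the O8 enoate beside the free C7 hydroxyl (acyl migration). The last steps must therefore avoid base and strong acid. The real difficulty is to close the strained medium ring while controlling C5, C6 and C7, and to tell five oxygen functions on nine carbons apart. The key step exploits the C7 carbinol of ring A lying next to the C5–C6 epoxide: an E-C5=C6 olefin bearing C7–OH is the product of an alkenyl-to-aldehyde addition, so ring A can be closed at C6–C7, and the new C7–OH then steers oxygen onto C5=C6. The threo C3/C4 diol is the C2-symmetric core of D-tartrate, and the erythro C8/C9 pair is a trans-epoxy alcohol opened with inversion.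

## Logic of the disconnections

26 ⇒ 25. No skeletal bond is cut; O3–H and O4–H are exchanged for O–Si bonds. The free triol epoxide is too labile to carry, so it is unmasked last. The demand is a desilylation that is neither basic nor strongly acidic, which is why triethylsilyl ethers are used.

25 ⇒ 24. The C5–O and C6–O bonds of ring B are cut, leaving the E-C5=C6 olefin. The cut is made here because O7 can deliver the oxygen. It removes two stereocentres and the most sensitive ring. The forward step must be erythro-selective with respect to C7 and must leave the enoate alone.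

24 ⇒ 23. The C6–C7 bond of ring A is cut between an alkenyl iodide (C6) and an aldehyde (C7). This opens the medium ring to an acyclic diester and removes the C7 centre. The forward step must be chemoselective for C–I and CHO, must run at high dilution, and must add to the aldehyde face that gives the 7,8-erythro carbinol.

23 ⇒ 22 ⇒ 21. No skeletal bond is cut; C7 is taken back to the alcohol and then to its silyl ether. The α-acyloxy aldehyde cannot be stored, so it is formed last. The demand is removal of a primary silyl ether beside two secondary ones, followed by a base-free oxidation.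

21 ⇒ 14 + 19. The O8–C1′ acyl bond is cut. This detaches the side chain with its own stereocentre. The forward step must acylate a hindered secondary hydroxyl that sits next to an ester without acyl migration and without touching C4′.

14 ⇒ 13 ⇒ 10 + 12. First the O7–Si bond, then the C9–O1 bond is cut and C9 is reconnected to the oxygen on C8 as an oxirane. This divides the molecule into two halves of similar size and derives C8 and C9 from one catalytic asymmetric reaction. The forward step must open the epoxy alcohol at C9 only, with clean inversion.

12 ⇒ 11. Both C–O bonds of the oxirane are cut, leaving an achiral E-allylic alcohol. The demand is enantioface selection by a tartrate ligand.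

10 ⇒ 8 ⇒ 6. C1 is reduced from acid to alcohol and the C1–O bond is cut, leaving a terminal C1=C2 olefin. This turns the acid into a hydrocarbon terminus. The demand is hydroboration of a terminal olefin in the presence of the iodoalkene.

6 ⇒ 4 ⇒ 3. The C1=C2 bond is cut (C1 from a methylene ylide, C2 from an ester carbon), then the C5=C6 bond (C6 from iodoform, C5 from an aldehyde). Both olefinations act on α-silyloxy carbonyl groups, so non-epimerising conditions and E-selectivity at C5=C6 are required.

3 ⇒ 2 ⇒ 1. One ester of a C2-symmetric diester is taken back from the aldehyde, then the two O–Si bonds are removed. C3 and C4 come from the chiral pool. The only demand is control of mono- versus bis-reduction.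

19 ⇒ 18 ⇒ 16 ⇒ 15. The C2′=C3′ bond is cut (stabilised ylide plus aldehyde) and the aldehyde is traced to the acid. The forward sequence must not racemise the α-branched aldehyde and must give the E-olefin.

## Other disconnections considered

Alternative 1: The cut is the C5–C6 bond together with the C5–O bond of ring B, dividing the chain into a C1–C5 allyl unit and a C6–C14 aldehyde. In the forward step the allylic sulfonium salt A3 is deprotonated to its ylide, which adds to aldehyde A2. The betaine then closes by displacement of the sulfide to give the trans vinyl epoxide A1.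
- In favour: it is convergent, it makes a C–C bond and the oxirane at once, and the trans geometry is inherent. The epoxide configuration is fixed on an open chain before any ring exists. On this point the alternative is better than the chosen plan, whose epoxide face depends on the conformation of ring A.
- Against: two new centres (C5, C6) arise in one intermolecular step. The aldehyde face is controlled only by the C7 silyloxy group, and the ylide face would need a stoichiometric chiral sulfide in place of the achiral A3. Allylic ylides can also rearrange sigmatropically and scramble the C3=C4 geometry.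
- Against, after A1: the C3/C4 diol must still be set by dihydroxylation beside an acid-labile vinyl epoxide. C1 must be oxidised, ring A closed by lactonisation at O9, and the PMB ether exchanged for the side chain, with four kinds of protecting group.
- Structure: the alternative builds ring B first and ring A last by C–O bond formation, and leaves C3/C4 to late reagent control. The chosen plan builds ring A by C–C bond formation and takes C3/C4 from tartrate.
- Mechanism: both are additions of a carbon nucleophile to an α-oxygenated aldehyde under Felkin-type control. They are equal in convergence, but the alternative must control two centres where the chosen plan controls one.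
- Step economy: roughly eight operations follow the union, so the chosen plan should be several steps shorter.

Alternative 2: The cut is the C9–O1 bond of ring A, with the C9 oxygen traced to a trans 8,9-epoxide. In the forward step the carboxyl group of epoxy acid A5 opens the Lewis-acid-activated epoxide at C9 with inversion, closing ring A and freeing the C8 hydroxyl in lactone A4.
- In favour: the stereochemical logic at C8/C9 (Sharpless-derived trans-epoxide, inversion at C9) is the same as in the chosen plan, so the two are equal here. No carboxyl activation is needed. O8 is released alone, so the side chain could be attached without the silylation and desilylation at O7. On this point the alternative is better.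
- Against: attack at C8 (nine-membered ring, exo) competes with attack at C9 (ten-membered ring, endo), and nothing in A5 directs the carboxylate to C9. In the chosen plan the free hydroxyl of the epoxy alcohol ties acid and epoxide to one titanium centre.
- Against: medium-ring closure by SN2 is slow, so oligomeric esters and Lewis-acid damage (silyl loss, epoxide rearrangement) compete. A5 still needs the C6–C7 bond and the C7 centre to be made intermolecularly. Three TBS ethers must be removed at the end, which is harsher than removing two triethylsilyl ethers.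
- Structure: the same bond is formed in both plans, intramolecularly here and intermolecularly in the chosen plan.
- Mechanism: carboxylate opening of an epoxide to a medium ring has far less precedent than chromium-mediated medium-ring closure.
- Step economy: about equal. The steps saved at O7/O8 are spent on the intermolecular C6–C7 union and extra silyl handling.

Alternative 3: The cut is the C2–C3 bond of ring A, an acetate aldol disconnection. In the forward step SmI2 reduces the C–Br bond of bromoacetate A7 to a trivalent samarium enolate, which adds to the C3 aldehyde in a chelated cyclic transition state to give hydroxy lactone A6.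
- In favour: this is an established way to medium-ring lactones. Chelation of samarium between the aldehyde oxygen and the C4 ether predicts the 3,4-threo carbinol that is required. This is as well founded as the Felkin argument at C7, so the two plans are equal here.
- In favour: ring B and all other centres are in place before closure, so no face-selective oxidation of the macrocycle is needed. On this point the alternative is better. The ring also closes at its least hindered bond.
- Against: SmI2 is a strong one-electron reductant. The ketyl of the α-alkoxy aldehyde can expel the C4 oxygen, the neighbouring epoxide can open reductively, and the enoate can be reduced. Alkenylchromium reagents do none of this.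
- Against: A7 must be assembled linearly with six stereocentres, an epoxy aldehyde and a bromoacetate on the hindered O9. Two PMB ethers must be removed oxidatively at the end.
- Structure: both plans form one bond, one ring and one stereocentre in the key step.
- Mechanism: both are carbonyl additions by a low-valent metal; chelation control here versus Felkin control in the chosen plan.
- Step economy: the chosen plan should be shorter, because it draws C3/C4 from a C2-symmetric source and joins two halves late.

Key step: step 16

Assumption: locants follow the lactone numbering O1, C1 (carbonyl) to C9 (pentyl-bearing carbon), with C10–C14 for the pentyl chain and primed locants for the acyl side chain; macrocycles are named as tetradecan-9-olides.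

Remark: 23 and 24 were compared centre by centre with 26 and have the target's spatial arrangement at every centre; the CIP letters at C4, C5 and C8 change along the route only because substituent priorities change. No structural correction was needed. Compound 23 is kept as the cyclisation substrate; what is added is the way its five oxygens are differentiated (O3/O4 as triethylsilyl ethers from step 1, O7 as a transient primary silyl ether, O8/O9 as the final esters).

## Route

Step 1
Reactants: 1 diethyl D-tartrate
Product: 2 diethyl (2S,3S)-2,3-bis(triethylsilyloxy)butanedioate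
Conditions: Et3SiCl (2.4 equiv), imidazole (5 equiv), 4-(dimethylamino)pyridine (0.1 equiv), DMF, 0 °C → rt
Reagents that add atoms: chlorotriethylsilane, CC[Si](Cl)(CC)CC
Why: Imidazole-promoted silylation of both secondary hydroxyls; triethylsilyl ethers are chosen because buffered HF·pyridine removes them at the end without base; no stereocentre is touched, so C3 and C4 come directly from the chiral pool.

Step 2
Reactants: 2 diethyl (2S,3S)-2,3-bis(triethylsilyloxy)butanedioate
Product: 3 ethyl (2S,3S)-4-oxo-2,3-bis(triethylsilyloxy)butanoate
Conditions: i-Bu2AlH (1.0 equiv), toluene, −78 °C; MeOH, aq. potassium sodium tartrate; unreacted 2 recycled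
Reagents that add atoms: none
Why: Partial ester reduction stops at the aldehyde because the α-alkoxy-chelated aluminium hemiacetal survives until work-up; 2 is C2-symmetric, so either ester gives the same product and only the statistical mono/bis ratio has to be managed by stoichiometry and recycling.

Step 3
Reactants: 3 ethyl (2S,3S)-4-oxo-2,3-bis(triethylsilyloxy)butanoate
Product: 4 ethyl (2S,3R,4E)-5-iodo-2,3-bis(triethylsilyloxy)pent-4-enoate
Conditions: CrCl2 (6 equiv), CHI3 (2 equiv), THF/1,4-dioxane (1:6), 0 °C → rt, dark
Reagents that add atoms: iodoform, IC(I)I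
Why: Takai olefination: the geminal dichromium species from CHI3 and divalent chromium adds to the aldehyde and eliminates to the E-iodoalkene, with dioxane raising the E preference; the medium is non-basic, so the α-silyloxy centre is not enolised and the ester and silyl ethers are inert.

Step 4
Reactants: 4 ethyl (2S,3R,4E)-5-iodo-2,3-bis(triethylsilyloxy)pent-4-enoate
Product: 6 (1E,3R,4R)-1-iodo-3,4-bis(triethylsilyloxy)hexa-1,5-diene, via aldehyde 5 (not isolated)
Conditions: i-Bu2AlH (1.05 equiv), CH2Cl2, −78 °C; then Ph3P=CH2 [Ph3PCH3Br (3.2 equiv), KN(SiMe3)2 (3.0 equiv), THF], −78 °C → rt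
Reagents that add atoms: methylenetriphenylphosphorane, C=P(c1ccccc1)(c1ccccc1)c1ccccc1
Why: One-pot partial reduction and Wittig methylenation: the aluminium hemiacetal releases the epimerisable aldehyde 5 only as the ylide traps it; the phosphonium salt is kept in slight excess over the amide base so that no free base can dehydroiodinate the iodoalkene.

Step 5
Reactants: 6 (1E,3R,4R)-1-iodo-3,4-bis(triethylsilyloxy)hexa-1,5-diene
Product: 8 (3R,4R,5E)-6-iodo-3,4-bis(triethylsilyloxy)hex-5-en-1-ol, via alkylborane 7 (not isolated)
Conditions: 9-borabicyclo[3.3.1]nonane (1.3 equiv), THF, 0 °C → rt; then 30% H2O2, aq. NaOAc, 0 °C → rt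
Reagents that add atoms: hydrogen peroxide, OO
Why: Anti-Markovnikov hydroboration and oxidation: the bulky borane adds to the terminal monosubstituted olefin far faster than to the electron-poor 1,2-disubstituted iodoalkene, and acetate-buffered peroxide oxidises the C–B bond without harming the C–I or Si–O bonds.

Step 6
Reactants: 8 (3R,4R,5E)-6-iodo-3,4-bis(triethylsilyloxy)hex-5-en-1-ol
Product: 10 (3R,4R,5E)-6-iodo-3,4-bis(triethylsilyloxy)hex-5-enoic acid, via aldehyde 9 (not isolated)
Conditions: PhI(OAc)2 (2.5 equiv), 2,2,6,6-tetramethylpiperidin-1-oxyl (0.2 equiv), MeCN/H2O (1:1), rt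
Reagents that add atoms: water, O
Why: Oxoammonium-catalysed oxidation takes the primary alcohol through aldehyde 9 and its hydrate to the acid under non-basic conditions, so β-elimination of the C3 silyloxy group is not expected and the iodoalkene is untouched.

Step 7
Reactants: 11 (E)-oct-2-en-1-ol
Product: 12 [(2S,3S)-3-pentyloxiran-2-yl]methanol
Conditions: Ti(OiPr)4 (0.1 equiv), L-(+)-diethyl tartrate (0.12 equiv), tert-butyl hydroperoxide (2 equiv, anhydrous), 4 Å molecular sieves, CH2Cl2, −20 °C
Reagents that add atoms: tert-butyl hydroperoxide, CC(C)(C)OO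
Why: Sharpless asymmetric epoxidation: with the L-(+)-tartrate ligand the titanium complex delivers oxygen to the olefin face that gives the (2S,3S)-epoxy alcohol from an E-disubstituted primary allylic alcohol, setting the future C8 (kept) and C9 (to be inverted).

Step 8
Reactants: 10 (3R,4R,5E)-6-iodo-3,4-bis(triethylsilyloxy)hex-5-enoic acid; 12 [(2S,3S)-3-pentyloxiran-2-yl]methanol
Product: 13 (2S,3R)-1,2-dihydroxyoctan-3-yl (3R,4R,5E)-6-iodo-3,4-bis(triethylsilyloxy)hex-5-enoate
Conditions: 12 (1.5 equiv), Ti(OiPr)4 (2.2 equiv), CH2Cl2, 0 °C → rt; aq. potassium sodium tartrate work-up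
Reagents that add atoms: none
Why: Ti(OiPr)4-mediated opening of a 2,3-epoxy alcohol by a carboxylic acid: epoxy alkoxide and carboxylate sit on the same tetravalent titanium centre and the carboxylate attacks C3 of the epoxy alcohol (the future C9) in an SN2 sense; inversion there gives 9R and the erythro 8,9-pair, while C8 keeps its configuration.

Step 9
Reactants: 13 (2S,3R)-1,2-dihydroxyoctan-3-yl (3R,4R,5E)-6-iodo-3,4-bis(triethylsilyloxy)hex-5-enoate
Product: 14 (2S,3R)-2-hydroxy-1-(triethylsilyloxy)octan-3-yl (3R,4R,5E)-6-iodo-3,4-bis(triethylsilyloxy)hex-5-enoate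
Conditions: Et3SiCl (1.05 equiv), imidazole (2 equiv), CH2Cl2, −40 → −20 °C
Reagents that add atoms: chlorotriethylsilane, CC[Si](Cl)(CC)CC
Why: Kinetic silylation: one equivalent of silyl chloride at low temperature should take the primary C7 hydroxyl in preference to the hindered secondary C8 hydroxyl flanked by an ester.

Step 10
Reactants: 15 (R)-2-methylbutanoic acid
Product: 16 (R)-2-methylbutan-1-ol
Conditions: LiAlH4 (1.5 equiv), Et2O, 0 °C → rt
Reagents that add atoms: none
Why: Hydride reduction of the acid to the primary alcohol; the carboxylate and aluminate intermediates are not enolised, so the α-centre keeps its R configuration.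

Step 11
Reactants: 16 (R)-2-methylbutan-1-ol
Product: 18 ethyl (2E,4R)-2,4-dimethylhex-2-enoate, via aldehyde 17 (not isolated)
Conditions: PhI(OAc)2 (1.1 equiv), 2,2,6,6-tetramethylpiperidin-1-oxyl (0.1 equiv), CH2Cl2, rt; then Ph3P=C(CH3)CO2Et (1.3 equiv), rt
Reagents that add atoms: ethyl 2-(triphenylphosphoranylidene)propanoate, CCOC(=O)C(C)=P(c1ccccc1)(c1ccccc1)c1ccccc1
Why: Tandem oxoammonium oxidation and Wittig olefination: the volatile, racemisation-prone aldehyde 17 is trapped in the flask by the weakly basic stabilised ylide, which gives the E-trisubstituted enoate.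

Step 12
Reactants: 18 ethyl (2E,4R)-2,4-dimethylhex-2-enoate
Product: 19 (2E,4R)-2,4-dimethylhex-2-enoic acid
Conditions: LiOH (4 equiv), THF/MeOH/H2O (3:1:1), rt → 40 °C; then 1 M HCl to pH 3
Reagents that add atoms: lithium hydroxide, [Li+].[OH-]
Why: Saponification of the conjugated ester; hydroxide adds to the carbonyl and does not usefully deprotonate the γ-position, so C4′ and the E geometry are kept.

Step 13
Reactants: 14 (2S,3R)-2-hydroxy-1-(triethylsilyloxy)octan-3-yl (3R,4R,5E)-6-iodo-3,4-bis(triethylsilyloxy)hex-5-enoate; 19 (2E,4R)-2,4-dimethylhex-2-enoic acid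
Product: 21 (2S,3R)-3-{[(3R,4R,5E)-6-iodo-3,4-bis(triethylsilyloxy)hex-5-enoyl]oxy}-1-(triethylsilyloxy)octan-2-yl (2E,4R)-2,4-dimethylhex-2-enoate, via mixed anhydride 20 (not isolated)
Conditions: 19 (1.5 equiv), 2,4,6-trichlorobenzoyl chloride (1.5 equiv), Et3N (2 equiv), toluene, rt, 1 h; then 14, 4-(dimethylamino)pyridine (2 equiv), toluene, 0 °C → rt
Reagents that add atoms: none
Why: Yamaguchi esterification: the pyridine attacks the less hindered enoyl carbonyl of 20 and the acylpyridinium acylates the C8 hydroxyl with retention; the acid has no α-hydrogen, so no ketene path can scramble it, and preforming 20 at low temperature lets acylation outrun migration of the O9 ester.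

Step 14
Reactants: 21 (2S,3R)-3-{[(3R,4R,5E)-6-iodo-3,4-bis(triethylsilyloxy)hex-5-enoyl]oxy}-1-(triethylsilyloxy)octan-2-yl (2E,4R)-2,4-dimethylhex-2-enoate
Product: 22 (2S,3R)-1-hydroxy-3-{[(3R,4R,5E)-6-iodo-3,4-bis(triethylsilyloxy)hex-5-enoyl]oxy}octan-2-yl (2E,4R)-2,4-dimethylhex-2-enoate
Conditions: HF·pyridine (limited), pyridine, THF, 0 °C; cold aq. NaHCO3 quench as soon as 21 is consumed
Reagents that add atoms: none
Why: Chemoselective protodesilylation: pyridine-buffered HF cleaves the unhindered primary silyl ether faster than the two vicinal secondary ones, and the weakly acidic medium disfavours migration of the conjugated, α-branched O8 acyl group to the freed O7.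

Step 15
Reactants: 22 (2S,3R)-1-hydroxy-3-{[(3R,4R,5E)-6-iodo-3,4-bis(triethylsilyloxy)hex-5-enoyl]oxy}octan-2-yl (2E,4R)-2,4-dimethylhex-2-enoate
Product: 23 (2R,3R)-3-{[(3R,4R,5E)-6-iodo-3,4-bis(triethylsilyloxy)hex-5-enoyl]oxy}-1-oxooctan-2-yl (2E,4R)-2,4-dimethylhex-2-enoate
Conditions: Dess–Martin periodinane (1.5 equiv), NaHCO3 (5 equiv), CH2Cl2, 0 °C → rt; crude aldehyde used at once
Reagents that add atoms: none
Why: Dess–Martin oxidation under bicarbonate buffer forms the α-acyloxy aldehyde without amine base, which avoids epimerisation at C8 and β-elimination of the O9 carboxylate; the descriptor at C8 changes from S to R by priority only.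

Step 16
Reactants: 23 (2R,3R)-3-{[(3R,4R,5E)-6-iodo-3,4-bis(triethylsilyloxy)hex-5-enoyl]oxy}-1-oxooctan-2-yl (2E,4R)-2,4-dimethylhex-2-enoate
Product: 24 (3R,4R,5E,7S,8S,9R)-8-[(2E,4R)-2,4-dimethylhex-2-enoyloxy]-7-hydroxy-3,4-bis(triethylsilyloxy)tetradec-5-en-9-olide
Conditions: CrCl2 (12 equiv), NiCl2 (0.12 equiv), degassed DMF, rt, 23 added over 10 h by syringe pump to a final 0.003 M; aq. potassium sodium tartrate work-up
Reagents that add atoms: none
Why: Intramolecular Nozaki–Hiyama–Kishi reaction: CrCl2 reduces NiCl2 to zerovalent nickel, which inserts into the C6–I bond with retention of the E geometry, and transmetallation gives a trivalent alkenylchromium species that adds to the C7 aldehyde; the chromium alkoxide is hydrolysed on work-up. The closest known reaction type is the chromium/nickel macrocyclisation of iodoalkenyl aldehydes to medium and large lactones. Ring A closes in a 10-exo-trig mode (C6 attacks the exocyclic C7=O), with the lactone ester, the silyl ethers and the E-olefin already in the chain, so no olefin geometry is at stake. The new C7 centre is controlled by C8: in the Felkin–Anh arrangement the C8–O bond lies anti to the incoming alkenyl group, which gives the 7,8-erythro (7S) carbinol, and the ring transition state is expected to reinforce this. The step needs chemoselectivity, and alkenylchromium reagents are weakly basic and add to aldehydes but not to the ester carbonyls or the enoate. It needs ring closure to outrun dimerisation, which high dilution and slow addition provide. It needs the aldehyde to survive, which the neutral medium allows (no enolisation at C8, no β-elimination at C9).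

Step 17
Reactants: 24 (3R,4R,5E,7S,8S,9R)-8-[(2E,4R)-2,4-dimethylhex-2-enoyloxy]-7-hydroxy-3,4-bis(triethylsilyloxy)tetradec-5-en-9-olide
Product: 25 (3R,4R,5S,6R,7S,8S,9R)-8-[(2E,4R)-2,4-dimethylhex-2-enoyloxy]-5,6-epoxy-7-hydroxy-3,4-bis(triethylsilyloxy)tetradecan-9-olide
Conditions: VO(acac)2 (0.1 equiv), tert-butyl hydroperoxide (1.5 equiv, anhydrous in decane), CH2Cl2, 0 °C → rt
Reagents that add atoms: tert-butyl hydroperoxide, CC(C)(C)OO
Why: Hydroxyl-directed epoxidation: the C7 alkoxide binds the pentavalent vanadium alkylperoxide and oxygen reaches C5=C6 only on the face where the O–C7–C6=C5 dihedral is small; with C8 on the inner side of the ring this is the face giving the erythro epoxy alcohol, the 5,6-configuration of 26. The C4 silyl ether cannot bind vanadium and sits away from that face, and the electron-poor enoate is not epoxidised.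

Step 18
Reactants: 25 (3R,4R,5S,6R,7S,8S,9R)-8-[(2E,4R)-2,4-dimethylhex-2-enoyloxy]-5,6-epoxy-7-hydroxy-3,4-bis(triethylsilyloxy)tetradecan-9-olide
Product: 26 (3R,4S,5R,6R,7S,8S,9R)-8-[(2E,4R)-2,4-dimethylhex-2-enoyloxy]-5,6-epoxy-3,4,7-trihydroxytetradecan-9-olide
Conditions: HF·pyridine (excess), pyridine, THF, 0 °C → rt; cold aq. NaHCO3 work-up
Reagents that add atoms: none
Why: Fluoride-mediated cleavage of both secondary triethylsilyl ethers under buffered, base-free conditions; this avoids Payne rearrangement, O8-to-O7 acyl migration and contraction to the γ-lactone, and the acidity is too weak to open the epoxide.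

## Compound list

1 | diethyl D-tartrate, diethyl (2S,3S)-2,3-dihydroxybutanedioate | CCOC(=O)[C@@H](O)[C@H](O)C(=O)OCC | starting material
2 | diethyl (2S,3S)-2,3-bis(triethylsilyloxy)butanedioate | CCOC(=O)[C@@H](O[Si](CC)(CC)CC)[C@H](O[Si](CC)(CC)CC)C(=O)OCC | intermediate
3 | ethyl (2S,3S)-4-oxo-2,3-bis(triethylsilyloxy)butanoate | CCOC(=O)[C@@H](O[Si](CC)(CC)CC)[C@H](O[Si](CC)(CC)CC)C=O | intermediate
4 | ethyl (2S,3R,4E)-5-iodo-2,3-bis(triethylsilyloxy)pent-4-enoate | CCOC(=O)[C@@H](O[Si](CC)(CC)CC)[C@H](O[Si](CC)(CC)CC)/C=C/I | intermediate
5 | (2S,3R,4E)-5-iodo-2,3-bis(triethylsilyloxy)pent-4-enal | O=C[C@@H](O[Si](CC)(CC)CC)[C@H](O[Si](CC)(CC)CC)/C=C/I | intermediate (not isolated)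
6 | (1E,3R,4R)-1-iodo-3,4-bis(triethylsilyloxy)hexa-1,5-diene | C=C[C@@H](O[Si](CC)(CC)CC)[C@H](O[Si](CC)(CC)CC)/C=C/I | intermediate
7 | 9-[(3R,4R,5E)-6-iodo-3,4-bis(triethylsilyloxy)hex-5-en-1-yl]-9-borabicyclo[3.3.1]nonane | C1CCC2CCCC1B2CC[C@@H](O[Si](CC)(CC)CC)[C@H](O[Si](CC)(CC)CC)/C=C/I | intermediate (not isolated)
8 | (3R,4R,5E)-6-iodo-3,4-bis(triethylsilyloxy)hex-5-en-1-ol | OCC[C@@H](O[Si](CC)(CC)CC)[C@H](O[Si](CC)(CC)CC)/C=C/I | intermediate
9 | (3R,4R,5E)-6-iodo-3,4-bis(triethylsilyloxy)hex-5-enal | O=CC[C@@H](O[Si](CC)(CC)CC)[C@H](O[Si](CC)(CC)CC)/C=C/I | intermediate (not isolated)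
10 | (3R,4R,5E)-6-iodo-3,4-bis(triethylsilyloxy)hex-5-enoic acid | OC(=O)C[C@@H](O[Si](CC)(CC)CC)[C@H](O[Si](CC)(CC)CC)/C=C/I | intermediate
11 | (E)-oct-2-en-1-ol | CCCCC/C=C/CO | starting material
12 | [(2S,3S)-3-pentyloxiran-2-yl]methanol | CCCCC[C@@H]1O[C@H]1CO | intermediate
13 | (2S,3R)-1,2-dihydroxyoctan-3-yl (3R,4R,5E)-6-iodo-3,4-bis(triethylsilyloxy)hex-5-enoate | CCCCC[C@@H](OC(=O)C[C@@H](O[Si](CC)(CC)CC)[C@H](O[Si](CC)(CC)CC)/C=C/I)[C@@H](O)CO | intermediate
14 | (2S,3R)-2-hydroxy-1-(triethylsilyloxy)octan-3-yl (3R,4R,5E)-6-iodo-3,4-bis(triethylsilyloxy)hex-5-enoate | CCCCC[C@@H](OC(=O)C[C@@H](O[Si](CC)(CC)CC)[C@H](O[Si](CC)(CC)CC)/C=C/I)[C@@H](O)CO[Si](CC)(CC)CC | intermediate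
15 | (R)-2-methylbutanoic acid | CC[C@@H](C)C(=O)O | starting material
16 | (R)-2-methylbutan-1-ol | CC[C@@H](C)CO | intermediate
17 | (R)-2-methylbutanal | CC[C@@H](C)C=O | intermediate (not isolated)
18 | ethyl (2E,4R)-2,4-dimethylhex-2-enoate | CCOC(=O)/C(C)=C/[C@H](C)CC | intermediate
19 | (2E,4R)-2,4-dimethylhex-2-enoic acid | OC(=O)/C(C)=C/[C@H](C)CC | intermediate
20 | (2E,4R)-2,4-dimethylhex-2-enoic 2,4,6-trichlorobenzoic anhydride | CC[C@@H](C)/C=C(\C)C(=O)OC(=O)c1c(Cl)cc(Cl)cc1Cl | intermediate (not isolated)
21 | (2S,3R)-3-{[(3R,4R,5E)-6-iodo-3,4-bis(triethylsilyloxy)hex-5-enoyl]oxy}-1-(triethylsilyloxy)octan-2-yl (2E,4R)-2,4-dimethylhex-2-enoate | CCCCC[C@@H](OC(=O)C[C@@H](O[Si](CC)(CC)CC)[C@H](O[Si](CC)(CC)CC)/C=C/I)[C@@H](OC(=O)/C(C)=C/[C@H](C)CC)CO[Si](CC)(CC)CC | intermediate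
22 | (2S,3R)-1-hydroxy-3-{[(3R,4R,5E)-6-iodo-3,4-bis(triethylsilyloxy)hex-5-enoyl]oxy}octan-2-yl (2E,4R)-2,4-dimethylhex-2-enoate | CCCCC[C@@H](OC(=O)C[C@@H](O[Si](CC)(CC)CC)[C@H](O[Si](CC)(CC)CC)/C=C/I)[C@@H](OC(=O)/C(C)=C/[C@H](C)CC)CO | intermediate
23 | (2R,3R)-3-{[(3R,4R,5E)-6-iodo-3,4-bis(triethylsilyloxy)hex-5-enoyl]oxy}-1-oxooctan-2-yl (2E,4R)-2,4-dimethylhex-2-enoate | CCCCC[C@@H](OC(=O)C[C@@H](O[Si](CC)(CC)CC)[C@H](O[Si](CC)(CC)CC)/C=C/I)[C@@H](OC(=O)/C(C)=C/[C@H](C)CC)C=O | intermediate
24 | (3R,4R,5E,7S,8S,9R)-8-[(2E,4R)-2,4-dimethylhex-2-enoyloxy]-7-hydroxy-3,4-bis(triethylsilyloxy)tetradec-5-en-9-olide | CCCCC[C@H]1OC(=O)C[C@@H](O[Si](CC)(CC)CC)[C@H](O[Si](CC)(CC)CC)/C=C/[C@H](O)[C@@H]1OC(=O)/C(C)=C/[C@H](C)CC | intermediate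
25 | (3R,4R,5S,6R,7S,8S,9R)-8-[(2E,4R)-2,4-dimethylhex-2-enoyloxy]-5,6-epoxy-7-hydroxy-3,4-bis(triethylsilyloxy)tetradecan-9-olide | CCCCC[C@H]1OC(=O)C[C@@H](O[Si](CC)(CC)CC)[C@H](O[Si](CC)(CC)CC)[C@H]2O[C@@H]2[C@H](O)[C@@H]1OC(=O)/C(C)=C/[C@H](C)CC | intermediate
26 | (3R,4S,5R,6R,7S,8S,9R)-8-[(2E,4R)-2,4-dimethylhex-2-enoyloxy]-5,6-epoxy-3,4,7-trihydroxytetradecan-9-olide (CNP0548321.2) | CCCCC[C@H]1OC(=O)C[C@@H](O)[C@H](O)[C@H]2O[C@@H]2[C@H](O)[C@@H]1OC(=O)/C(C)=C/[C@H](C)CC | target

## Step count and least certain steps

Total step count: 18. Longest linear sequence: 14 steps from 1 (steps 1–6, 8, 9, 13–18).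

**Step 16 (key step).**
- What may go wrong: facial selectivity at C7 may be poor, because the conformation of the closing ring and not the Felkin–Anh preference alone decides which aldehyde face is reached. Intermolecular coupling or simple reduction of the C–I bond may compete if closure is slow. The aldehyde may lose the O9 carboxylate by β-elimination on the Lewis-acidic chromium salts.
- Fallback (sets out from 23, returns at 24): the cyclisation is run without regard to the C7 outcome. The allylic alcohols, 24 together with its C7 epimer F1, are oxidised as a mixture with Dess–Martin periodinane and NaHCO3 to the ring enone F2.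
- F2 is then reduced under reagent control with a 2-methyl-CBS-oxazaborolidine (3,3-diphenyl-1-methyltetrahydro-1H,3H-pyrrolo[1,2-c][1,3,2]oxazaborole) and catecholborane at −78 °C. Both catalyst antipodes are available, so the one that delivers hydride to the face giving 7S is used, with Luche reduction as the substrate-controlled comparison.
- This moves the control of C7 from the C–C bond formation to a ketone reduction.

**Step 8.**
- What may go wrong: the O9 acyl group may migrate to O8 or O7 in the product diol while it is bound to titanium. The acid may be transesterified to its isopropyl ester, or attack at C3 of the epoxy alcohol may be incomplete in regioselectivity.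
- Fallback (sets out from 10, returns at 13): commercial (R)-oct-1-en-3-ol F3 is epoxidised with Ti(OiPr)4, D-(−)-diisopropyl tartrate and tert-butyl hydroperoxide. This is the matched pairing for this enantiomer and should give the erythro epoxy alcohol F4.
- F4 is esterified with 10 under Yamaguchi conditions, with retention at C9, to give epoxy ester F5. The terminal epoxide of F5 is then hydrolysed at its CH2 carbon with water and the matched enantiomer of N,N′-bis(3,5-di-tert-butylsalicylidene)-1,2-cyclohexanediaminocobalt acetate (trivalent cobalt), giving 13.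
- The C9–O bond is then made by acylation with retention instead of epoxide opening with inversion, and no titanium alkoxide meets the ester.

**Step 14.**
- What may go wrong: one of the secondary silyl ethers at O3/O4 may be lost with the primary one, or the O8 acyl group may migrate to the freed primary O7 during the reaction or on silica.
- Fallback (sets out from 21, returns at 23, no new compound): direct Swern oxidation of the primary triethylsilyl ether ((COCl)2, DMSO, CH2Cl2, −78 → −40 °C; then i-Pr2NEt, −78 °C, cold pH 7 quench). The activated sulfoxide attacks only the unhindered primary silyl ether, so the free alcohol 22 is never formed and steps 14 and 15 merge. The price is brief exposure of the aldehyde to a hindered amine at low temperature.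

**Step 17.**
- What may go wrong: oxygen may be delivered to the wrong olefin face if the ring conformer that places O7 near the olefin plane is not the reactive one. The reaction may also be slow at a hindered ring carbinol, allowing epoxide opening by the Lewis-acidic catalyst.
- Fallback (sets out from 24, returns at 25, no new compound): reagent-controlled Sharpless epoxidation with stoichiometric Ti(OiPr)4, D-(−)-diisopropyl tartrate and tert-butyl hydroperoxide at −20 °C.
- For the 7S carbinol (alkenyl and C8 arranged as in the enantiomer that reacts fast with the D-tartrate) this is the matched pairing. The titanium tartrate transition state gives erythro epoxy alcohols from secondary E-allylic alcohols largely regardless of substrate bias, so the face is chosen by the ligand and not by the ring.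

## Further compounds

F1 | step 16 | (3R,4R,5E,7R,8S,9R)-8-[(2E,4R)-2,4-dimethylhex-2-enoyloxy]-7-hydroxy-3,4-bis(triethylsilyloxy)tetradec-5-en-9-olide (C7 epimer of 24) | CCCCC[C@H]1OC(=O)C[C@@H](O[Si](CC)(CC)CC)[C@H](O[Si](CC)(CC)CC)/C=C/[C@@H](O)[C@@H]1OC(=O)/C(C)=C/[C@H](C)CC
F2 | step 16 | (3R,4R,5E,8R,9R)-8-[(2E,4R)-2,4-dimethylhex-2-enoyloxy]-7-oxo-3,4-bis(triethylsilyloxy)tetradec-5-en-9-olide | CCCCC[C@H]1OC(=O)C[C@@H](O[Si](CC)(CC)CC)[C@H](O[Si](CC)(CC)CC)/C=C/C(=O)[C@@H]1OC(=O)/C(C)=C/[C@H](C)CC
F3 | step 8 | (R)-oct-1-en-3-ol | CCCCC[C@@H](O)C=C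
F4 | step 8 | (R)-1-[(S)-oxiran-2-yl]hexan-1-ol | CCCCC[C@@H](O)[C@@H]1CO1
F5 | step 8 | (R)-1-[(S)-oxiran-2-yl]hexyl (3R,4R,5E)-6-iodo-3,4-bis(triethylsilyloxy)hex-5-enoate | CCCCC[C@@H](OC(=O)C[C@@H](O[Si](CC)(CC)CC)[C@H](O[Si](CC)(CC)CC)/C=C/I)[C@@H]1CO1
F0 | step 14 | none | none
F0 | step 17 | none | none
A1 | alternative 1 | trans-5,6-epoxide of (3E)-1,7-bis(tert-butyldimethylsilyloxy)-8-(4-methoxybenzyloxy)-9-(triethylsilyloxy)tetradec-3-ene, C5–C9 configured as in 26 | CC(C)(C)[Si](C)(C)OCC/C=C/[C@H]1O[C@@H]1[C@H](O[Si](C)(C)C(C)(C)C)[C@H](OCc1ccc(OC)cc1)[C@H](O[Si](CC)(CC)CC)CCCCC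
A2 | alternative 1 | 2-(tert-butyldimethylsilyloxy)-3-(4-methoxybenzyloxy)-4-(triethylsilyloxy)nonanal, configured as C7–C9 of 26 | O=C[C@H](O[Si](C)(C)C(C)(C)C)[C@H](OCc1ccc(OC)cc1)[C@H](O[Si](CC)(CC)CC)CCCCC
A3 | alternative 1 | 1-[(2E)-5-(tert-butyldimethylsilyloxy)pent-2-en-1-yl]tetrahydrothiophenium bromide | CC(C)(C)[Si](C)(C)OCC/C=C/C[S+]1CCCC1.[Br-]
A4 | alternative 2 | (5E)-3,4,7-tris(tert-butyldimethylsilyloxy)-8-hydroxytetradec-5-en-9-olide, configured as in 26 | CCCCC[C@H]1OC(=O)C[C@@H](O[Si](C)(C)C(C)(C)C)[C@H](O[Si](C)(C)C(C)(C)C)/C=C/[C@H](O[Si](C)(C)C(C)(C)C)[C@@H]1O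
A5 | alternative 2 | (5E)-3,4,7-tris(tert-butyldimethylsilyloxy)-8,9-epoxytetradec-5-enoic acid with trans-(8R,9S) epoxide | OC(=O)C[C@@H](O[Si](C)(C)C(C)(C)C)[C@H](O[Si](C)(C)C(C)(C)C)/C=C/[C@H](O[Si](C)(C)C(C)(C)C)[C@@H]1O[C@H]1CCCCC
A6 | alternative 3 | 8-[(2E,4R)-2,4-dimethylhex-2-enoyloxy]-5,6-epoxy-3-hydroxy-4,7-bis(4-methoxybenzyloxy)tetradecan-9-olide, configured as in 26 | CCCCC[C@H]1OC(=O)C[C@@H](O)[C@H](OCc2ccc(OC)cc2)[C@H]2O[C@@H]2[C@H](OCc2ccc(OC)cc2)[C@@H]1OC(=O)/C(C)=C/[C@H](C)CC
A7 | alternative 3 | C9 bromoacetate of the C3–C14 epoxy aldehyde bearing 4-methoxybenzyl ethers at O4 and O7 and the side-chain ester at O8 | CCCCC[C@@H](OC(=O)CBr)[C@@H](OC(=O)/C(C)=C/[C@H](C)CC)[C@@H](OCc1ccc(OC)cc1)[C@H]1O[C@@H]1[C@@H](OCc1ccc(OC)cc1)C=O
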